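Every electrophile charged stands afterwards as electrophile, as target, or as something unread. In Tuesday's flask, where electrophile meets nucleophile charged as protonated nucleophile beside free base, the electrophile and target readings at 3.00 min are 11.9% and 4.7%. So 83.4% of the limiting reagent, charged in the smallest amount, sits in something unread.

in all of them: electrophile 0.72 M; free base 1.44 M
- Tuesday's: protonated nucleophile 0.792 M; the very flask that is asked about, followed so far
- Thursday's: protonated nucleophile 1.6 M; run made earlier
- flask: protonated nucleophile 0.792 M; time 8.0 min

| run | time / min | electrophile / % | target / % |
|---|---|---|---|
| Tuesday's | 0.200 | 88.9 | 4.3 |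
| Tuesday's | 0.667 | 63.8 | 4.7 |
| Tuesday's | 1.00 | 48.5 | 6.9 |
| Tuesday's | 2.00 | 23.9 | 6.9 |
| Tuesday's | 2.50 | 16.1 | 4.6 |
| Tuesday's | 3.00 | 11.9 | 4.7 |
| Thursday's | 0.667 | 46.2 | 8.2 |
| Thursday's | 1.00 | 32.5 | 10.3 |
| Thursday's | 2.00 | 9.4 | 10.6 |
| Thursday's | 3.00 | 3.3 | 11.3 |
| Thursday's | 5.00 | 0 | 11.2 |
| Thursday's | 8.00 | 1.8 | 10.3 |

(readings scatter by 1 percentage point)

- the earlier runs do not show how much of nucleophile is bound; that part of a forecast is a guess

* part of the electrophile that has reacted at 8.0 min
* share of the unused nucleophile that is free and not bound as protonated nucleophile, at 8.0 min

Tuesday's electrophile readings give a first-order constant of 0.718 /min, so this reckoning puts 99.7% reacted at 8.0 min. The bench rule for the nucleophile says that 2.00 equivalents of free base to electrophile cover the acid. But the protonated nucleophile brings acid of its own, so the rule stops where the acid load, the charged protonated nucleophile plus the whole electrophile, as one acid each, over the free base, passes one. Here the load is 1.05, just past that border. But that load counts every electrophile as setting one acid free, and what the unread part of Tuesday's flask sets free is not read. In this reckoning the load stays under one as long as less than 90.0% of the electrophile charged sets acid free. Then free base is left over, and if free base takes acid ahead of nucleophile, which is an assumption, the unused nucleophile stands free rather than bound.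

The forecast gives 99.6% reacted (98.5% to 100%) and 60% free (25% to 90%), a lower free share than this reckoning expects, and remarks: “This is a guess, since bound nucleophile was never measured, so the range is wide”.

The flask gives 99.4% reacted and 98.8% free, above the forecast's range.

    electrophile + nucleophile → acid set free + target (k = 0.0110 /M/s)
    nucleophile + acid set free ⇌ protonated nucleophile, settled at all times (K = 37.0 /M)
    acid set free + free base ⇌ salt of the base (K = 11000 /M, k = 2.10 /M/s)
    electrophile + target → side product A (k = 0.130 /M/s)
    electrophile + acid set free → side product B (k = 0.130 /M/s)

In this flask, at 8.00 min, the salt of the base stands at 1.10 M, which over the free base charged is 0.763 against the load of 1.05, and 23.7% of the free base is left, with side product A at 88.0%, each percentage of it holding two electrophile. The neighbour charged with 0.36 M of free base has a load of 4.20, and its charged protonated nucleophile over its free base is already 2.20. In that neighbour 0.27% of the free base is left, side product B reaches 41.8%, and the free share is 44.7%.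

The runs are simulated with made-up constants; the scatter is artificial.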